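**Retrosynthetic overview**

1. Target 24 ⇐ late C14–H allylic oxidation (SeO2), lactone α‑methylenation, Stille hydroxymethylation (C15) and tigloylation at C6, all from the ten‑membered vinylogous acyl triflate 16.
2. 16 ⇐ ten‑membered 1,3‑diketone 15 ⇐ key step: SmI2 aldol/Grob ring expansion of cyclopentanone mesylate 12 (C4–C5 made, C4–C10 broken, C1=C10 created; 5‑ring → 10‑ring).
3. 12 ⇐ cyclopentane‑1,3‑dione 4 (C1–C4, C10) + lactone aldehyde 5 (reductive alkylation, C9–C10), MeI (C14), vinyl → bromoacetyl (C5, C6).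
4. C8 comes from butenolide 1, C7 from anti‑selective vinyl conjugate addition, C6 from CBS reduction.
5. Ring order: γ‑lactone (present in 1) → cyclopentane (from 4) → transient 5/7/5 tricycle → ten‑membered carbocycle.

Assumption: the (R)‑enantiomer of 5‑(hydroxymethyl)furan‑2(5H)‑one is taken as commercial like its antipode; positions are quoted in germacrane numbering (C1–C15); 9–14 are mixtures at the two cyclopentane centres that vanish in step 7 (unspecified in the SMILES); 15–23 are drawn as the expected major C1=C10 isomer.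

**Route**

Step 1
Reactants: 1 (R)-5-(hydroxymethyl)furan-2(5H)-one; 2 vinylmagnesium bromide
Product: 3 (4S,5R)-5-(hydroxymethyl)-4-vinyldihydrofuran-2(3H)-one
Conditions: 2 (2.3 equiv), CuBr·SMe2 (10 mol%), THF, −78 → −30 °C; 1 M HCl
Reagents that add atoms: none
Why: Copper‑catalysed conjugate addition of the vinyl Grignard reagent, in which the first equivalent only deprotonates the hydroxyl and the vinyl group enters anti to the C5 substituent, so C7 is set trans to C8.

Step 2
Reactants: 3 (4S,5R)-5-(hydroxymethyl)-4-vinyldihydrofuran-2(3H)-one; 4 cyclopentane-1,3-dione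
Product: 7 2-{[(2S,3S)-5-oxo-3-vinyltetrahydrofuran-2-yl]methyl}cyclopentane-1,3-dione, via aldehyde 5 (not isolated), via alkylidene dione 6 (not isolated)
Conditions: Dess–Martin periodinane, CH2Cl2, 0 °C → rt; then 4, Hantzsch ester, L‑proline (10 mol%), CH2Cl2, rt
Reagents that add atoms: none
Why: Dess–Martin oxidation gives the sensitive α‑oxy aldehyde, which is consumed at once in a proline‑catalysed Knoevenagel condensation/Hantzsch‑ester conjugate reduction (three‑component reductive alkylation) that C‑alkylates the dione and leaves C7 and C8 untouched.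

Step 3
Reactants: 7 2-{[(2S,3S)-5-oxo-3-vinyltetrahydrofuran-2-yl]methyl}cyclopentane-1,3-dione
Product: 8 2-methyl-2-{[(2S,3S)-5-oxo-3-vinyltetrahydrofuran-2-yl]methyl}cyclopentane-1,3-dione
Conditions: MeI, K2CO3, acetone, 45 °C
Reagents that add atoms: iodomethane, CI
Why: Enolate C‑alkylation of the acidic 2‑alkyl‑1,3‑dione creates the quaternary C10 carrying the future C14, and carbonate does not deprotonate the lactone.

Step 4
Reactants: 8 2-methyl-2-{[(2S,3S)-5-oxo-3-vinyltetrahydrofuran-2-yl]methyl}cyclopentane-1,3-dione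
Product: 9 3-hydroxy-2-methyl-2-{[(2S,3S)-5-oxo-3-vinyltetrahydrofuran-2-yl]methyl}cyclopentan-1-one
Conditions: NaBH4 (0.3 equiv), MeOH–CH2Cl2, −78 → −40 °C
Reagents that add atoms: none
Why: Hydride mono‑reduction of the strained non‑enolisable 1,3‑dione is much faster than attack on the lactone, hydride enters mainly anti to the larger C2 substituent, and both new stereocentres are destroyed in step 7.

Step 5
Reactants: 9 3-hydroxy-2-methyl-2-{[(2S,3S)-5-oxo-3-vinyltetrahydrofuran-2-yl]methyl}cyclopentan-1-one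
Product: 10 2-methyl-3-oxo-2-{[(2S,3S)-5-oxo-3-vinyltetrahydrofuran-2-yl]methyl}cyclopentyl methanesulfonate
Conditions: MsCl, Et3N, CH2Cl2, 0 °C
Reagents that add atoms: methanesulfonyl chloride, CS(=O)(=O)Cl
Why: O‑Sulfonylation places the nucleofuge 1,3 to the remaining ketone, and the quaternary α‑carbon rules out E1cB elimination.

Step 6
Reactants: 10 2-methyl-3-oxo-2-{[(2S,3S)-5-oxo-3-vinyltetrahydrofuran-2-yl]methyl}cyclopentyl methanesulfonate
Product: 12 2-{[(2S,3R)-3-(bromoacetyl)-5-oxotetrahydrofuran-2-yl]methyl}-2-methyl-3-oxocyclopentyl methanesulfonate, via bromohydrin 11 (not isolated)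
Conditions: NBS, acetone–H2O (4:1), 0 °C; extractive work‑up; then Dess–Martin periodinane, CH2Cl2, rt
Reagents that add atoms: N-bromosuccinimide, O=C1CCC(=O)N1Br; water, O
Why: Bromohydrin formation on the only alkene (water opens the bromonium ion at the internal carbon) followed by Dess–Martin oxidation gives the bromomethyl ketone as a regiodefined enolate precursor, and C7 stays in the thermodynamically preferred trans arrangement on the lactone.

Step 7
Reactants: 12 2-{[(2S,3R)-3-(bromoacetyl)-5-oxotetrahydrofuran-2-yl]methyl}-2-methyl-3-oxocyclopentyl methanesulfonate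
Product: 15 (3aR,9Z,11aS)-10-methyl-3a,5,7,8,11,11a-hexahydrocyclodeca[b]furan-2,4,6(3H)-trione, via samarium enolate 13 (not isolated), via bicyclic samarium aldolate 14 (not isolated)
Conditions: SmI2 (2.3 equiv), THF, slow addition of 12 (final 5 mM), −78 °C → rt; 0.5 M HCl
Reagents that add atoms: none
Why: Proposed new method: two‑electron reduction of the C–Br bond gives the regiodefined samarium(III) enolate (the lactone α‑CH2 is never deprotonated), which adds to the cyclopentanone to close a seven‑membered aldol ring, and the resulting alkoxide, 1,3 to the mesylate, undergoes Grob fragmentation (C4–C10 cleaved, C1=C10 formed, the major cis‑mesylate giving the ring‑cis alkene) to the ten‑membered 1,3‑diketone; the closest known chemistry is the SmI2 Barbier‑cyclisation/Grob‑fragmentation cascade of iodoalkyl keto mesylates and the SmI2 Reformatsky‑type aldol cyclisation of α‑bromo ketones, but an enolate‑triggered ring expansion of this kind has not been shown.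

Step 8
Reactants: 15 (3aR,9Z,11aS)-10-methyl-3a,5,7,8,11,11a-hexahydrocyclodeca[b]furan-2,4,6(3H)-trione
Product: 16 (3aR,5E,9Z,11aS)-10-methyl-2,4-dioxo-2,3,3a,4,7,8,11,11a-octahydrocyclodeca[b]furan-6-yl trifluoromethanesulfonate
Conditions: Tf2O (1.05 equiv), pyridine, CH2Cl2, −78 °C
Reagents that add atoms: trifluoromethanesulfonic anhydride, O=S(=O)(OS(=O)(=O)C(F)(F)F)C(F)(F)F
Why: Enol triflate formation of the cyclic 1,3‑diketone is expected at the less hindered C4 oxygen (flanked by CH2, not by the ring‑fusion CH), and the ten‑membered ring holds the enol ring‑cis so that C3 and C6 are cis across C4=C5 as in the target.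

Step 9
Reactants: 16 (3aR,5E,9Z,11aS)-10-methyl-2,4-dioxo-2,3,3a,4,7,8,11,11a-octahydrocyclodeca[b]furan-6-yl trifluoromethanesulfonate
Product: 17 (3aS,4R,5E,9Z,11aS)-4-hydroxy-10-methyl-2-oxo-2,3,3a,4,7,8,11,11a-octahydrocyclodeca[b]furan-6-yl trifluoromethanesulfonate
Conditions: (S)-2-methyl-CBS-oxazaborolidine (30 mol%), catecholborane (1.5 equiv), toluene, −78 → −40 °C; MeOH, then aqueous work‑up
Reagents that add atoms: none
Why: Corey–Bakshi–Shibata reduction under reagent control, with the β‑triflyloxyalkenyl group as the large substituent, sets C6 as the 6β‑alcohol (labelled R here only because the triflate raises the priority of C5), and the neutral boron alkoxide avoids fragmentation of the β‑triflyloxy carbinol.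

Step 10
Reactants: 17 (3aS,4R,5E,9Z,11aS)-4-hydroxy-10-methyl-2-oxo-2,3,3a,4,7,8,11,11a-octahydrocyclodeca[b]furan-6-yl trifluoromethanesulfonate; 18 (E)-2-methylbut-2-enoyl chloride (tigloyl chloride)
Product: 19 (3aR,4R,5E,9Z,11aS)-10-methyl-2-oxo-6-(trifluoromethylsulfonyloxy)-2,3,3a,4,7,8,11,11a-octahydrocyclodeca[b]furan-4-yl (E)-2-methylbut-2-enoate
Conditions: 18 (1.5 equiv), pyridine, DMAP (10 mol%), CH2Cl2, 0 °C → rt
Reagents that add atoms: none
Why: DMAP‑catalysed esterification of the secondary allylic alcohol proceeds with retention at C6 and without forming an alkoxide.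

Step 11
Reactants: 19 (3aR,4R,5E,9Z,11aS)-10-methyl-2-oxo-6-(trifluoromethylsulfonyloxy)-2,3,3a,4,7,8,11,11a-octahydrocyclodeca[b]furan-4-yl (E)-2-methylbut-2-enoate
Product: 20 (3aR,4S,5E,9Z,11aS)-6-(hydroxymethyl)-10-methyl-2-oxo-2,3,3a,4,7,8,11,11a-octahydrocyclodeca[b]furan-4-yl (E)-2-methylbut-2-enoate
Conditions: Bu3SnCH2OH (1.5 equiv), Pd(PPh3)4 (5 mol%), CuI (10 mol%), CsF (2 equiv), DMF, 45 °C
Reagents that add atoms: (tributylstannyl)methanol, CCCC[Sn](CCCC)(CCCC)CO
Why: Copper/fluoride‑accelerated Stille cross‑coupling transfers the hydroxymethyl group to the alkenyl triflate with retention of alkene geometry, placing C15 trans to C6, and the mild temperature is chosen to keep Pd(0) from ionising the hindered allylic tiglate.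

Step 12
Reactants: 20 (3aR,4S,5E,9Z,11aS)-6-(hydroxymethyl)-10-methyl-2-oxo-2,3,3a,4,7,8,11,11a-octahydrocyclodeca[b]furan-4-yl (E)-2-methylbut-2-enoate
Product: 23 (3aR,4S,5E,9Z,11aS)-6-(hydroxymethyl)-10-methyl-3-methylidene-2-oxo-2,3,3a,4,7,8,11,11a-octahydrocyclodeca[b]furan-4-yl (E)-2-methylbut-2-enoate, via Mannich base 21 (not isolated), via methiodide 22 (not isolated)
Conditions: LiHMDS (2.2 equiv), THF, −78 °C; Eschenmoser's salt (3 equiv), −78 → 0 °C; AcOH quench; then MeI, MeOH, rt; then aq. NaHCO3, EtOAc, rt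
Reagents that add atoms: N,N-dimethylmethyleneiminium iodide, C=[N+](C)C.[I-] (iodomethane, CI, only quaternises 21 and leaves again with the amine)
Why: Mannich reaction of the lactone lithium enolate (the primary alkoxide is a spectator), exhaustive N‑methylation and β‑elimination install the exocyclic methylene (Eschenmoser methylenation) without touching C7.

Step 13
Reactants: 23 (3aR,4S,5E,9Z,11aS)-6-(hydroxymethyl)-10-methyl-3-methylidene-2-oxo-2,3,3a,4,7,8,11,11a-octahydrocyclodeca[b]furan-4-yl (E)-2-methylbut-2-enoate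
Product: 24 (3aR,4S,5E,9E,11aS)-6,10-bis(hydroxymethyl)-3-methylidene-2-oxo-2,3,3a,4,7,8,11,11a-octahydrocyclodeca[b]furan-4-yl (E)-2-methylbut-2-enoate
Conditions: SeO2 (0.5 equiv), t‑BuOOH (3 equiv), CH2Cl2, 0 °C → rt
Reagents that add atoms: tert-butyl hydroperoxide, CC(C)(C)OO (oxygen relayed by the SeO2 catalyst, O=[Se]=O)
Why: Selenium dioxide allylic oxidation (ene reaction then [2,3]-shift) attacks the electron‑richer C1=C10 alkene at its (E)-methyl group C14 and leaves the hydroxymethyl group trans to C2, while C4=C5 is deactivated by its allylic acyloxy and hydroxyl groups; any minor C1=C10 isomer is expected to converge on the same product, as in the known conversion of germacranolide C10‑methyl groups into ring‑cis C14 alcohols.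

**Compound list**

1 | (R)-5-(hydroxymethyl)furan-2(5H)-one | O=C1C=C[C@H](CO)O1 | starting material
2 | vinylmagnesium bromide | C=C[Mg]Br | starting material
3 | (4S,5R)-5-(hydroxymethyl)-4-vinyldihydrofuran-2(3H)-one | O=C1C[C@@H](C=C)[C@H](CO)O1 | intermediate
4 | cyclopentane-1,3-dione | O=C1CCC(=O)C1 | starting material
5 | (2R,3S)-5-oxo-3-vinyltetrahydrofuran-2-carbaldehyde | O=C1C[C@@H](C=C)[C@H](C=O)O1 | intermediate
6 | 2-{[(2R,3S)-5-oxo-3-vinyltetrahydrofuran-2-yl]methylidene}cyclopentane-1,3-dione | O=C1C[C@@H](C=C)[C@H](C=C2C(=O)CCC2=O)O1 | intermediate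
7 | 2-{[(2S,3S)-5-oxo-3-vinyltetrahydrofuran-2-yl]methyl}cyclopentane-1,3-dione | O=C1C[C@@H](C=C)[C@H](CC2C(=O)CCC2=O)O1 | intermediate
8 | 2-methyl-2-{[(2S,3S)-5-oxo-3-vinyltetrahydrofuran-2-yl]methyl}cyclopentane-1,3-dione | O=C1C[C@@H](C=C)[C@H](CC2(C)C(=O)CCC2=O)O1 | intermediate
9 | 3-hydroxy-2-methyl-2-{[(2S,3S)-5-oxo-3-vinyltetrahydrofuran-2-yl]methyl}cyclopentan-1-one (cyclopentane diastereomers) | O=C1C[C@@H](C=C)[C@H](CC2(C)C(O)CCC2=O)O1 | intermediate
10 | 2-methyl-3-oxo-2-{[(2S,3S)-5-oxo-3-vinyltetrahydrofuran-2-yl]methyl}cyclopentyl methanesulfonate | O=C1C[C@@H](C=C)[C@H](CC2(C)C(OS(C)(=O)=O)CCC2=O)O1 | intermediate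
11 | 2-{[(2S,3S)-3-(2-bromo-1-hydroxyethyl)-5-oxotetrahydrofuran-2-yl]methyl}-2-methyl-3-oxocyclopentyl methanesulfonate | O=C1C[C@@H](C(O)CBr)[C@H](CC2(C)C(OS(C)(=O)=O)CCC2=O)O1 | intermediate
12 | 2-{[(2S,3R)-3-(bromoacetyl)-5-oxotetrahydrofuran-2-yl]methyl}-2-methyl-3-oxocyclopentyl methanesulfonate | O=C1C[C@@H](C(=O)CBr)[C@H](CC2(C)C(OS(C)(=O)=O)CCC2=O)O1 | intermediate
13 | diiodosamarium(III) enolate of 12 (terminal enolate C5=C6–O–Sm) | O=C1C[C@@H](C(=C)O[Sm](I)I)[C@H](CC2(C)C(OS(C)(=O)=O)CCC2=O)O1 | intermediate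
14 | bicyclic samarium(III) aldolate (lactone/cycloheptanone/cyclopentane tricycle, alkoxide at C4, mesylate at C1) | O=C1C[C@H]2C(=O)CC3(O[Sm](I)I)CCC(OS(C)(=O)=O)C3(C)C[C@@H]2O1 | intermediate
15 | (3aR,9Z,11aS)-10-methyl-3a,5,7,8,11,11a-hexahydrocyclodeca[b]furan-2,4,6(3H)-trione (trans‑fused lactone, ketones at C4 and C6) | C1C(=O)O[C@H]2C/C(C)=C\CCC(=O)CC(=O)[C@H]12 | intermediate
16 | (3aR,5E,9Z,11aS)-10-methyl-2,4-dioxo-2,3,3a,4,7,8,11,11a-octahydrocyclodeca[b]furan-6-yl trifluoromethanesulfonate | C1C(=O)O[C@H]2C/C(C)=C\CC/C(OS(=O)(=O)C(F)(F)F)=C\C(=O)[C@H]12 | intermediate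
17 | (3aS,4R,5E,9Z,11aS)-4-hydroxy-10-methyl-2-oxo-2,3,3a,4,7,8,11,11a-octahydrocyclodeca[b]furan-6-yl trifluoromethanesulfonate | C1C(=O)O[C@H]2C/C(C)=C\CC/C(OS(=O)(=O)C(F)(F)F)=C\[C@H](O)[C@H]12 | intermediate
18 | (E)-2-methylbut-2-enoyl chloride (tigloyl chloride) | C/C=C(\C)C(=O)Cl | starting material
19 | (3aR,4R,5E,9Z,11aS)-10-methyl-2-oxo-6-(trifluoromethylsulfonyloxy)-2,3,3a,4,7,8,11,11a-octahydrocyclodeca[b]furan-4-yl (E)-2-methylbut-2-enoate | C1C(=O)O[C@H]2C/C(C)=C\CC/C(OS(=O)(=O)C(F)(F)F)=C\[C@H](OC(=O)/C(C)=C/C)[C@H]12 | intermediate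
20 | (3aR,4S,5E,9Z,11aS)-6-(hydroxymethyl)-10-methyl-2-oxo-2,3,3a,4,7,8,11,11a-octahydrocyclodeca[b]furan-4-yl (E)-2-methylbut-2-enoate | C1C(=O)O[C@H]2C/C(C)=C\CC/C(CO)=C\[C@H](OC(=O)/C(C)=C/C)[C@H]12 | intermediate
21 | 3-[(dimethylamino)methyl] derivative of 20 (Mannich base, C3 epimers) | CN(C)CC1C(=O)O[C@H]2C/C(C)=C\CC/C(CO)=C\[C@H](OC(=O)/C(C)=C/C)[C@H]12 | intermediate
22 | trimethylammonium iodide of 21 (methiodide) | C[N+](C)(C)CC1C(=O)O[C@H]2C/C(C)=C\CC/C(CO)=C\[C@H](OC(=O)/C(C)=C/C)[C@H]12.[I-] | intermediate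
23 | (3aR,4S,5E,9Z,11aS)-6-(hydroxymethyl)-10-methyl-3-methylidene-2-oxo-2,3,3a,4,7,8,11,11a-octahydrocyclodeca[b]furan-4-yl (E)-2-methylbut-2-enoate | C=C1C(=O)O[C@H]2C/C(C)=C\CC/C(CO)=C\[C@H](OC(=O)/C(C)=C/C)[C@H]12 | intermediate
24 | (3aR,4S,5E,9E,11aS)-6,10-bis(hydroxymethyl)-3-methylidene-2-oxo-2,3,3a,4,7,8,11,11a-octahydrocyclodeca[b]furan-4-yl (E)-2-methylbut-2-enoate (CNP0275462.1) | C=C1C(=O)O[C@H]2C/C(CO)=C\CC/C(CO)=C\[C@H](OC(=O)/C(C)=C/C)[C@H]12 | target

**Step count and risks**

Total step count: 13. Longest linear sequence: 13 steps (1 → 24; 2, 4 and 18 enter as single building blocks).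

Steps most likely to fail:

Step 7 (the proposed SmI2 aldol/Grob ring expansion). The seven‑membered aldol onto a hindered ketone may lose to simple protonation of the enolate, or the samarium alkoxide may not fragment. The fallback uses only known reactions, separates the two events and changes the bond‑forming chemistry. It sets out from 12: zinc dust and TMSCl convert the bromo ketone regiospecifically into the terminal trimethylsilyl enol ether F1. TiCl4 (CH2Cl2, −78 °C) then closes the seven‑membered ring by an intramolecular Mukaiyama aldol addition to the cyclopentanone, giving the bicyclic β‑hydroxy ketone F2. KOt‑Bu in THF triggers the classical Wharton–Grob fragmentation of this 1,3‑hydroxy mesylate, and the route is rejoined at 15.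

Step 9 (configuration at C6). The branched C7 side may compete with the alkenyl group as the large substituent, or the ring may impose its own facial bias. The fallback sets out from 16: if reduction (CBS, or a substrate‑controlled Luche reduction with NaBH4/CeCl3) gives mainly the C6‑epimeric allylic alcohol F3, this is esterified with inversion under Mitsunobu conditions (tiglic acid, PPh3, DIAD, THF, 0 °C). The configuration is then fixed by SN2 displacement rather than by hydride delivery, step 10 is no longer needed, and the route is rejoined at 19.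

Step 11 (Stille coupling beside an allylic tiglate). Pd(0) may ionise the allylic ester or the sp3 transfer from tin may be too slow at 45 °C. The fallback sets out from 16 and moves the coupling ahead of the ester. Stille hydroxymethylation of the activated vinylogous acyl triflate (Bu3SnCH2OH, Pd(PPh3)4, LiCl, dioxane, 80 °C) gives the hydroxymethyl enone F4. TBSCl/imidazole gives the silyl ether F5, CBS reduction as in step 9 gives the allylic alcohol F6, and tigloyl chloride/pyridine gives the tiglate F7. HF·pyridine removes the silyl group and the route is rejoined at 20, at the cost of two extra steps.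

Further compounds
F1 | step 7 | 2-methyl-3-oxo-2-{[(2S,3R)-5-oxo-3-(1-trimethylsilyloxyvinyl)tetrahydrofuran-2-yl]methyl}cyclopentyl methanesulfonate | O=C1C[C@@H](C(=C)O[Si](C)(C)C)[C@H](CC2(C)C(OS(C)(=O)=O)CCC2=O)O1
F2 | step 7 | bicyclic β-hydroxy ketone (lactone/cycloheptanone/cyclopentane tricycle, free OH at C4, mesylate at C1) | O=C1C[C@H]2C(=O)CC3(O)CCC(OS(C)(=O)=O)C3(C)C[C@@H]2O1
F3 | step 9 | C6 epimer of 17 (4-epi alcohol, cyclodeca[b]furan numbering) | C1C(=O)O[C@H]2C/C(C)=C\CC/C(OS(=O)(=O)C(F)(F)F)=C\[C@@H](O)[C@H]12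
F4 | step 11 | (3aR,5E,9Z,11aS)-6-(hydroxymethyl)-10-methyl-3,3a,7,8,11,11a-hexahydrocyclodeca[b]furan-2,4-dione | C1C(=O)O[C@H]2C/C(C)=C\CC/C(CO)=C\C(=O)[C@H]12
F5 | step 11 | tert-butyldimethylsilyl ether of F4 | C1C(=O)O[C@H]2C/C(C)=C\CC/C(CO[Si](C)(C)C(C)(C)C)=C\C(=O)[C@H]12
F6 | step 11 | 6β-alcohol from F5 (C6 configured as in 20) | C1C(=O)O[C@H]2C/C(C)=C\CC/C(CO[Si](C)(C)C(C)(C)C)=C\[C@H](O)[C@H]12
F7 | step 11 | tert-butyldimethylsilyl ether of 20 | C1C(=O)O[C@H]2C/C(C)=C\CC/C(CO[Si](C)(C)C(C)(C)C)=C\[C@H](OC(=O)/C(C)=C/C)[C@H]12
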